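**Retrosynthetic overview**

1. The route rests on the gem-dimethylcyclopropane C6–C7–C11, cis-fused to the cycloheptane (C1, C5–C10) directly beside the bare methylene C8. C8 is taken back to a ketone and C7 to a diazo carbon, so that one metal carbene adds across an isobutenyl group (C6=C11) on C5 of a cyclopentane and closes the seven- and three-membered rings together (bonds C6–C7 and C7–C11).
2. Before the key step: the cyclopentane comes from (R)-4-silyloxy-2-methylcyclopentenone by conjugate addition and alkylation (C5, C4). C1 and C10 follow from enol-ether oxidation, a spirobutenolide and a methyl conjugate addition.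
3. After the key step: C8 deoxygenation, bridged C1–O–C9' lactone, aryllithium acylation with SNAr closure of the benzoxepine, benzylic methallylation at C9', hydrogenation, double formylation.
4. Ring order: cyclopentane (bought) → cycloheptane and cyclopropane (one step) → arene attached → oxepine.

Key step: step 17

Convention: atoms carry the locants of the target (cyclopentane C1–C5; cycloheptane C1, C5–C10; cyclopropane C6, C7, C11; benzylic carbon C9'). β is the face of the cyclopentane that carries the C4 methyl group, α the opposite face.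
Remark: 4 is used as the commercial THF solution. Compounds 7, 8, 12, 13 and 37 are mixtures at a centre or double bond that is erased later, so their SMILES leave it open.

**Route**

Step 1
Reactants: 1 (R)-4-(tert-butyldimethylsilyloxy)cyclopent-2-en-1-one
Product: 2 (R)-4-(tert-butyldimethylsilyloxy)-2-iodocyclopent-2-en-1-one
Conditions: I2, pyridine, CH2Cl2, 0 °C → rt
Reagents that add atoms: iodine, II
Why: Pyridine-mediated α-iodination of an enone (conjugate addition of pyridine, iodination of the enolate, E1cB loss of pyridine) is the standard entry to 2-iodocycloenones and leaves the silyloxy stereocentre untouched.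

Step 2
Reactants: 2 (R)-4-(tert-butyldimethylsilyloxy)-2-iodocyclopent-2-en-1-one
Product: 3 (R)-4-(tert-butyldimethylsilyloxy)-2-methylcyclopent-2-en-1-one
Conditions: Me4Sn, Pd2(dba)3 (2.5 mol %), AsPh3 (10 mol %), NMP, 60 °C
Reagents that add atoms: tetramethyltin, C[Sn](C)(C)C
Why: Stille coupling of the vinyl iodide under neutral conditions installs the future C4 methyl group without β-elimination of the silyloxy group.

Step 3
Reactants: 3 (R)-4-(tert-butyldimethylsilyloxy)-2-methylcyclopent-2-en-1-one; 4 2-methylprop-1-enylmagnesium bromide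
Product: 5 silyl enol ether (C3 OTMS, C3=C4, C4 methyl, C1 α-OTBS, C5 β-isobutenyl)
Conditions: CuBr·SMe2 (10 mol %), TMSCl, HMPA, THF, −78 °C; Et3N quench
Reagents that add atoms: chlorotrimethylsilane, C[Si](C)(C)Cl
Why: Copper-catalysed conjugate addition of the alkenyl Grignard reagent, accelerated by TMSCl, should deliver the isobutenyl group to C5 on the face opposite the C1 silyloxy group (the anti rule of 4-silyloxycyclopentenones) and trap the regiodefined enolate as its silyl enol ether.

Step 4
Reactants: 5 silyl enol ether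
Product: 6 cyclopentan-3-one with C1 α-OTBS, C4 α-CH2OBn, C4 β-CH3, C5 β-isobutenyl
Conditions: BnOCH2Cl, ZnBr2 (10 mol %), CH2Cl2, 0 °C → rt
Reagents that add atoms: benzyl chloromethyl ether, ClCOCc1ccccc1
Why: Lewis-acid (Mukaiyama-type) alkylation of the silyl enol ether with the α-chloro ether forms the C4 quaternary centre by C-alkylation only, the oxocarbenium ion entering anti to the vicinal C5 isobutenyl group so that CH2OBn becomes α and the methyl β.

Step 5
Reactants: 6 cyclopentan-3-one
Product: 7 cyclopentan-3-ol (C3 epimers)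
Conditions: NaBH4, MeOH, 0 °C
Reagents that add atoms: none
Why: Borohydride reduction of the hindered ketone spares the silyl ether, the benzyl ether and the alkene, and the new carbinol centre is erased in step 7 so its configuration does not matter.

Step 6
Reactants: 7 cyclopentan-3-ol
Product: 8 C3 O-phenyl thionocarbonate
Conditions: PhOC(S)Cl, pyridine, DMAP (cat.), CH2Cl2, rt
Reagents that add atoms: O-phenyl chlorothionoformate, S=C(Cl)Oc1ccccc1
Why: DMAP-catalysed acylation gives the Barton–McCombie substrate without a strong base that could trigger 1,3-silyl migration or retro-aldol cleavage.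

Step 7
Reactants: 8 C3 O-phenyl thionocarbonate
Product: 9 cyclopentane with C1 α-OTBS, C4 α-CH2OBn, C4 β-CH3, C5 β-isobutenyl
Conditions: Bu3SnH, AIBN (cat.), toluene, 100 °C
Reagents that add atoms: none
Why: Barton–McCombie radical deoxygenation removes the C3 oxygen, the secondary radical being reduced by the stannane faster than it can add to the alkene (only 4-exo or 5-endo modes are open).

Step 8
Reactants: 9 silyl ether
Product: 10 cyclopentan-1-ol (C1 α-OH)
Conditions: TBAF, THF, rt
Reagents that add atoms: none
Why: Fluoride cleavage of the secondary silyl ether is selective and leaves the benzyl ether and alkene intact.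

Step 9
Reactants: 10 cyclopentan-1-ol
Product: 11 3-(benzyloxymethyl)-3-methyl-2-(2-methylprop-1-enyl)cyclopentan-1-one (C1 ketone, isobutenyl cis to the C4 methyl)
Conditions: Dess–Martin periodinane, CH2Cl2, 0 °C → rt
Reagents that add atoms: none
Why: Dess–Martin oxidation is near-neutral, so the β,γ-unsaturated ketone should form without epimerisation at C5 or migration of the alkene into conjugation.

Step 10
Reactants: 11 cyclopentan-1-one
Product: 12 C1 methoxymethylene enol ether (E/Z mixture)
Conditions: Ph3P(CH2OMe)Cl, KHMDS, THF, 0 °C → rt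
Reagents that add atoms: (methoxymethyl)triphenylphosphonium chloride, COC[P+](c1ccccc1)(c1ccccc1)c1ccccc1.[Cl-]
Why: Wittig methoxymethylenation turns the ketone into an electron-rich exocyclic alkene, carbonyl addition of the small ylide being expected to outrun deprotonation of the hindered C5–H; the enol-ether geometry is irrelevant.

Step 11
Reactants: 12 enol ether
Product: 14 1-hydroxycyclopentane-1-carbaldehyde (C1 α-OH and β-CHO), via methoxy epoxide 13 (not isolated)
Conditions: dimethyldioxirane (acetone solution), CH2Cl2, −78 °C; then THF/H2O, NaH2PO4, 0 °C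
Reagents that add atoms: dimethyldioxirane, CC1(C)OO1; water, O
Why: In this Rubottom-type oxidation the dioxirane epoxidises the enol ether far faster than the trisubstituted alkene and from the α face, anti to the vicinal β-isobutenyl group, so hydrolysis of the epoxy ether gives the α-hydroxy aldehyde with the C1–O bond α.

Step 12
Reactants: 14 α-hydroxy aldehyde
Product: 16 spirobutenolide (C1 spiro; ring O1–C8(=O)–C9=C10), via (Z)-hydroxy enoate 15 (not isolated)
Conditions: (CF3CH2O)2P(O)CH2CO2Me, KHMDS, 18-crown-6, THF, −78 °C; then PPTS (cat.), toluene, 60 °C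
Reagents that add atoms: methyl bis(2,2,2-trifluoroethyl)phosphonoacetate, COC(=O)CP(=O)(OCC(F)(F)F)OCC(F)(F)F
Why: Still–Gennari Z-selective Horner–Wadsworth–Emmons olefination places the ester cis to the tertiary hydroxyl, which then lactonises to the butenolide.

Step 13
Reactants: 16 spirobutenolide
Product: 18 β-methyl spirolactone (C10 methyl), via silyl ketene acetal 17 (not isolated)
Conditions: MeMgBr, CuBr·SMe2 (10 mol %), TMSCl, THF, −78 → −40 °C; aq NH4Cl
Reagents that add atoms: methylmagnesium bromide, C[Mg]Br
Why: In this copper-catalysed conjugate addition the methyl group should attack C10 on the butenolide face turned toward the C2 methylene, because the other face is covered by the isobutenyl group on C5 (cis to C10 on the cyclopentane), which sets the C10 configuration of the target.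

Step 14
Reactants: 18 β-methyl spirolactone
Product: 19 lithium γ-hydroxy carboxylate
Conditions: LiOH·H2O, THF/MeOH/H2O, 50 °C; evaporate, dry by toluene azeotrope
Reagents that add atoms: lithium hydroxide, [Li+].[OH-]
Why: Saponification opens the lactone and the salt is kept basic and dry, so the tertiary γ-hydroxy acid cannot relactonise.

Step 15
Reactants: 19 lithium γ-hydroxy carboxylate
Product: 21 3-methyl-4-oxy acid with C1 OTES, via bis(triethylsilyl) derivative 20 (not isolated)
Conditions: TESOTf (2.5 equiv), 2,6-lutidine, CH2Cl2, −78 → 0 °C; then THF/H2O, NaH2PO4, rt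
Reagents that add atoms: triethylsilyl triflate, CC[Si](CC)(CC)OS(=O)(=O)C(F)(F)F
Why: The silyl triflate silylates both the carboxylate and the tertiary alcohol, and the labile silyl ester alone is hydrolysed on mild aqueous work-up, leaving the C1 triethylsilyl ether.

Step 16
Reactants: 21 silyloxy acid
Product: 23 diazoketone (C7 diazo carbon, C8 ketone), via mixed anhydride 22 (not isolated)
Conditions: i-BuOCOCl, Et3N, THF, −20 °C; then CH2N2, Et2O, 0 °C → rt
Reagents that add atoms: diazomethane, C=[N+]=[N-]
Why: Acylation of diazomethane by the mixed carbonic anhydride (first stage of an Arndt–Eistert sequence) gives the α-diazoketone without free HCl, so the tertiary silyl ether survives.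

Step 17
Reactants: 23 diazoketone
Product: 24 tricyclic C8 ketone with the 5-7-3 carbon skeleton (C1 α-OTES, C4 α-CH2OBn, H6 and H7 β, C11 on the side of H5)
Conditions: Cu(CF3COCHCOCF3)2 (5 mol %), CH2Cl2, reflux, slow addition of 23 (final 0.005 M)
Reagents that add atoms: none
Why: Loss of N2 at copper gives an electrophilic metal carbene at C7 that adds in a concerted, asynchronous [2+1] step across the electron-rich C6=C11 bond, the closest known reaction type being the copper- or rhodium-catalysed intramolecular cyclopropanation of unsaturated α-diazoketones. The cycloheptanone (C1, C5, C6, C7, C8, C9, C10) closes in a 7-exo sense by the C7–C6 bond, with C11 left outside that ring, and the cyclopropane closes in the same event by the C7–C11 bond. C7 is fixed by the cis fusion that a three-membered ring on a seven-membered ring demands, so H6 and H7 are cis. C6 is fixed by the conformation of the isobutenyl group: allylic 1,3-strain with the (Z)-methyl group on C11 holds H5 eclipsed with C6=C11, and the tether from C1 can reach only the alkene face turned toward C1, which places C11 syn to H5 and H6 anti to H5. The step needs chemoselectivity for the alkene over C–H insertion and ylide formation; this is secured because the 1,5-positions offer only the quaternary C1 and a primary methyl C–H, the silyl and benzyl ethers are remote and poor ylide donors, and the trisubstituted alkene is the most nucleophilic site within reach.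

Step 18
Reactants: 24 tricyclic C8 ketone
Product: 26 tricyclic tertiary alcohol (C8 methylene and C1 α-OH; C4 α-CH2OBn), via hydrazone 25 (not isolated)
Conditions: N2H4·H2O, KOH, diethylene glycol, 130 °C then 195 °C
Reagents that add atoms: none
Why: Wolff–Kishner reduction (Huang–Minlon procedure) removes the C8 carbonyl, the cyclopropylcarbinyl anion being protonated by the glycol before it can open, and the hot hydroxide also cleaves the triethylsilyl ether.

Step 19
Reactants: 26 tricyclic tertiary alcohol benzyl ether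
Product: 27 diol (C1 α-OH, C4 α-CH2OH)
Conditions: H2 (1 atm), Pd/C, EtOAc/EtOH, rt
Reagents that add atoms: none
Why: Hydrogenolysis cleaves the benzyl ether, and the saturated, hindered gem-dimethylcyclopropane is not opened under these mild conditions.

Step 20
Reactants: 27 diol
Product: 28 hydroxy acid (C9' carboxylic acid on C4, C1 α-OH)
Conditions: TEMPO (20 mol %), PhI(OAc)2 (2.2 equiv), MeCN/H2O, rt
Reagents that add atoms: water, O
Why: The oxoammonium-mediated oxidation takes the primary alcohol through the aldehyde hydrate to the acid and cannot touch the tertiary alcohol.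

Step 21
Reactants: 28 hydroxy acid
Product: 30 bridged lactone (C1–O–C9'(=O)–C4), via mixed anhydride 29 (not isolated)
Conditions: 2,4,6-trichlorobenzoyl chloride, Et3N, THF, rt; then DMAP, toluene, 80 °C
Reagents that add atoms: none
Why: Yamaguchi lactonisation closes the 2-oxabicyclo[2.2.1]heptan-3-one, which is possible only because the C1 oxygen and the C4 carboxyl group are both on the α face.

Step 22
Reactants: 31 5-fluorobenzene-1,3-diol
Product: 32 1,3-bis(benzyloxy)-5-fluorobenzene
Conditions: BnBr, K2CO3, DMF, 60 °C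
Reagents that add atoms: benzyl bromide, BrCc1ccccc1
Why: Williamson etherification protects both phenols as ethers that are removed later by the same hydrogenation that makes the isobutyl group.

Step 23
Reactants: 32 1,3-bis(benzyloxy)-5-fluorobenzene
Product: 33 1,5-bis(benzyloxy)-2-bromo-3-fluorobenzene
Conditions: NBS, MeCN, 0 °C
Reagents that add atoms: N-bromosuccinimide, BrN1C(=O)CCC1=O
Why: Electrophilic bromination should go para to one benzyloxy group and ortho to the other at the less hindered position next to fluorine, not between the two ethers.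

Step 24
Reactants: 33 1,5-bis(benzyloxy)-2-bromo-3-fluorobenzene; 30 bridged lactone
Product: 36 tetracyclic aryl ketone (C9' ketone; aryl ether O on C1; two OBn), via aryllithium 34 (not isolated), via lithium alkoxide 35 (not isolated)
Conditions: 33, t-BuLi (2 equiv), THF, −78 °C; 30, −78 → −40 °C; then DMPU, 60 °C
Reagents that add atoms: none
Why: Bromine–lithium exchange gives an ortho-fluoroaryllithium that is stable at −78 °C and opens the strained lactone by acyl substitution; the released C1 alkoxide then displaces the fluoride ortho to the new ketone (SNAr), closing the seven-membered oxepine ring.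

Step 25
Reactants: 36 tetracyclic aryl ketone
Product: 37 C9' benzylic alcohol (epimers)
Conditions: LiAlH4, THF, 0 °C → rt
Reagents that add atoms: none
Why: Hydride reduction of the hindered aryl ketone gives the benzylic alcohol, whose configuration is lost on ionisation in the next step.

Step 26
Reactants: 37 C9' benzylic alcohol
Product: 38 C9' 2-methylallyl compound (C9' configured as in the target; two OBn)
Conditions: 2-methylallyltrimethylsilane, Bi(OTf)3 (5 mol %), CH2Cl2, −40 → 0 °C
Reagents that add atoms: 2-methylallyltrimethylsilane, CC(=C)C[Si](C)(C)C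
Why: In this Hosomi–Sakurai benzylic substitution the Lewis acid ionises the alcohol to a 2,4,6-trioxygenated benzylic cation that cannot eliminate or rearrange to a better cation, and the allylsilane should attack it on the face turned toward the one-carbon bridge C5, away from the endo hydrogens of the C2–C3 bridge, which puts the new carbon chain on the C5 side as in the target.

Step 27
Reactants: 38 C9' 2-methylallyl compound
Product: 39 C9' isobutyl bisphenol
Conditions: H2 (1 atm), Pd/C, EtOAc/MeOH, rt
Reagents that add atoms: none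
Why: One hydrogenation saturates the 1,1-disubstituted alkene to the isobutyl group and cleaves both aryl benzyl ethers, while the cyclopropane and the tertiary alkyl aryl ether are inert.

Step 28
Reactants: 39 C9' isobutyl bisphenol
Product: 41 CNP0189833.2 (target), via bis(iminium) salt 40 (not isolated)
Conditions: POCl3, DMF, EtOAc, 0 °C → rt; then H2O, 50 °C
Reagents that add atoms: N,N-dimethylformamide, CN(C)C=O; water, O
Why: Vilsmeier–Haack formylation attacks the two remaining ring positions of the phloroglucinol-type arene, each flanked by two oxygen substituents, and hydrolysis of the bis(iminium) salt gives the dialdehyde.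

**Compound list**

1 | (R)-4-(tert-butyldimethylsilyloxy)cyclopent-2-en-1-one | CC(C)(C)[Si](C)(C)O[C@@H]1CC(=O)C=C1 | starting material
2 | (R)-4-(tert-butyldimethylsilyloxy)-2-iodocyclopent-2-en-1-one | CC(C)(C)[Si](C)(C)O[C@@H]1CC(=O)C(I)=C1 | intermediate
3 | (R)-4-(tert-butyldimethylsilyloxy)-2-methylcyclopent-2-en-1-one | CC(C)(C)[Si](C)(C)O[C@@H]1CC(=O)C(C)=C1 | intermediate
4 | 2-methylprop-1-enylmagnesium bromide | CC(C)=C[Mg]Br | starting material
5 | silyl enol ether: C3 OTMS, C3=C4, C4 methyl, C1 α-OTBS, C5 β-isobutenyl (OTBS and isobutenyl trans) | CC(C)(C)[Si](C)(C)O[C@@H]1CC(O[Si](C)(C)C)=C(C)[C@H]1C=C(C)C | intermediate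
6 | cyclopentan-3-one: C1 α-OTBS, C4 α-CH2OBn, C4 β-CH3, C5 β-isobutenyl | CC(C)(C)[Si](C)(C)O[C@@H]1CC(=O)[C@](C)(COCc2ccccc2)[C@H]1C=C(C)C | intermediate
7 | cyclopentan-3-ol derived from 6, C3 epimer mixture | CC(C)(C)[Si](C)(C)O[C@@H]1CC(O)[C@](C)(COCc2ccccc2)[C@H]1C=C(C)C | intermediate
8 | C3 O-phenyl thionocarbonate of 7, C3 epimer mixture | CC(C)(C)[Si](C)(C)O[C@@H]1CC(OC(=S)Oc2ccccc2)[C@](C)(COCc2ccccc2)[C@H]1C=C(C)C | intermediate
9 | cyclopentane: C1 α-OTBS, C4 α-CH2OBn, C4 β-CH3, C5 β-isobutenyl | CC(C)(C)[Si](C)(C)O[C@@H]1CC[C@](C)(COCc2ccccc2)[C@H]1C=C(C)C | intermediate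
10 | cyclopentan-1-ol: C1 α-OH, C4 α-CH2OBn, C4 β-CH3, C5 β-isobutenyl | O[C@@H]1CC[C@](C)(COCc2ccccc2)[C@H]1C=C(C)C | intermediate
11 | 3-(benzyloxymethyl)-3-methyl-2-(2-methylprop-1-enyl)cyclopentan-1-one, isobutenyl cis to the methyl | O=C1CC[C@](C)(COCc2ccccc2)[C@H]1C=C(C)C | intermediate
12 | C1 methoxymethylene enol ether of 11, E/Z mixture | COC=C1CC[C@](C)(COCc2ccccc2)[C@H]1C=C(C)C | intermediate
13 | spiro methoxy epoxide, epoxide oxygen α on C1, C10 epimers | COC1O[C@@]12CC[C@](C)(COCc3ccccc3)[C@H]2C=C(C)C | intermediate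
14 | 1-hydroxycyclopentane-1-carbaldehyde: C1 α-OH, C1 β-CHO, C4 α-CH2OBn, C4 β-CH3, C5 β-isobutenyl | O=C[C@@]1(O)CC[C@](C)(COCc2ccccc2)[C@H]1C=C(C)C | intermediate
15 | methyl (Z)-3-(1-hydroxycyclopentyl)prop-2-enoate derived from 14 | COC(=O)/C=C\[C@@]1(O)CC[C@](C)(COCc2ccccc2)[C@H]1C=C(C)C | intermediate
16 | spirobutenolide: lactone O α on C1, C10=C9 | O=C1C=C[C@@]2(O1)CC[C@](C)(COCc3ccccc3)[C@H]2C=C(C)C | intermediate
17 | silyl ketene acetal (2-trimethylsilyloxy-4,5-dihydrofuran) with C10 methyl | C[Si](C)(C)OC1=C[C@H](C)[C@@]2(O1)CC[C@](C)(COCc3ccccc3)[C@H]2C=C(C)C | intermediate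
18 | β-methyl spirolactone, C10 methyl on the lactone face toward C2 | O=C1C[C@H](C)[C@@]2(O1)CC[C@](C)(COCc3ccccc3)[C@H]2C=C(C)C | intermediate
19 | lithium 3-(1-hydroxycyclopentyl)butanoate derived from 18 | [Li+].[O-]C(=O)C[C@H](C)[C@@]1(O)CC[C@](C)(COCc2ccccc2)[C@H]1C=C(C)C | intermediate
20 | triethylsilyl ester and C1 triethylsilyl ether of the acid | CC[Si](CC)(CC)OC(=O)C[C@H](C)[C@@]1(O[Si](CC)(CC)CC)CC[C@](C)(COCc2ccccc2)[C@H]1C=C(C)C | intermediate
21 | 3-[1-(triethylsilyloxy)cyclopentyl]butanoic acid (C8 acid, C10 methyl, C1 α-OTES) | OC(=O)C[C@H](C)[C@@]1(O[Si](CC)(CC)CC)CC[C@](C)(COCc2ccccc2)[C@H]1C=C(C)C | intermediate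
22 | isobutyl carbonic mixed anhydride of 21 | CC(C)COC(=O)OC(=O)C[C@H](C)[C@@]1(O[Si](CC)(CC)CC)CC[C@](C)(COCc2ccccc2)[C@H]1C=C(C)C | intermediate
23 | diazoketone: C7 diazo, C8 ketone, C10 methyl, C1 α-OTES, C4 α-CH2OBn, C5 β-isobutenyl | [N-]=[N+]=CC(=O)C[C@H](C)[C@@]1(O[Si](CC)(CC)CC)CC[C@](C)(COCc2ccccc2)[C@H]1C=C(C)C | intermediate
24 | tricyclic C8 ketone, 5-7-3 skeleton, cyclopropane C11 on the side of H5 | O=C1C[C@H](C)[C@@]2(O[Si](CC)(CC)CC)CC[C@](C)(COCc3ccccc3)[C@H]2[C@H]4[C@@H]1C4(C)C | intermediate
25 | C8 hydrazone of 24 | NN=C1C[C@H](C)[C@@]2(O[Si](CC)(CC)CC)CC[C@](C)(COCc3ccccc3)[C@H]2[C@H]4[C@@H]1C4(C)C | intermediate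
26 | tricyclic tertiary alcohol: C8 methylene, C1 α-OH, C4 α-CH2OBn | C1C[C@H](C)[C@@]2(O)CC[C@](C)(COCc3ccccc3)[C@H]2[C@H]4[C@@H]1C4(C)C | intermediate
27 | tricyclic diol: C1 α-OH, C4 α-CH2OH | C1C[C@H](C)[C@@]2(O)CC[C@](C)(CO)[C@H]2[C@H]4[C@@H]1C4(C)C | intermediate
28 | tricyclic hydroxy acid: C1 α-OH, C4 α-CO2H | C1C[C@H](C)[C@@]2(O)CC[C@](C)(C(=O)O)[C@H]2[C@H]4[C@@H]1C4(C)C | intermediate
29 | 2,4,6-trichlorobenzoic mixed anhydride of 28 | C1C[C@H](C)[C@@]2(O)CC[C@](C)(C(=O)OC(=O)c3c(Cl)cc(Cl)cc3Cl)[C@H]2[C@H]4[C@@H]1C4(C)C | intermediate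
30 | bridged lactone C1–O–C9'(=O)–C4 | C1C[C@H](C)[C@@]23CC[C@](C)(C(=O)O3)[C@H]2[C@H]4[C@@H]1C4(C)C | intermediate
31 | 5-fluorobenzene-1,3-diol | Oc1cc(O)cc(F)c1 | starting material
32 | 1,3-bis(benzyloxy)-5-fluorobenzene | Fc1cc(OCc2ccccc2)cc(OCc2ccccc2)c1 | intermediate
33 | 1,5-bis(benzyloxy)-2-bromo-3-fluorobenzene | Fc1cc(OCc2ccccc2)cc(OCc2ccccc2)c1Br | intermediate
34 | [2,4-bis(benzyloxy)-6-fluorophenyl]lithium | [Li]c1c(F)cc(OCc2ccccc2)cc1OCc1ccccc1 | intermediate
35 | lithium C1 alkoxide of the C9' aryl ketone | [Li+].C1C[C@H](C)[C@@]2([O-])CC[C@](C)(C(=O)c3c(F)cc(OCc5ccccc5)cc3OCc3ccccc3)[C@H]2[C@H]4[C@@H]1C4(C)C | intermediate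
36 | tetracyclic aryl ketone: C9' ketone, aryl ether on C1, two benzyloxy groups | O=C1c2c(OCc5ccccc5)cc(OCc5ccccc5)cc2O[C@]23CC[C@@]1(C)[C@H]2[C@H]1[C@@H](CC[C@@H]3C)C1(C)C | intermediate
37 | C9' benzylic alcohol, C9' epimers | OC1c2c(OCc5ccccc5)cc(OCc5ccccc5)cc2O[C@]23CC[C@@]1(C)[C@H]2[C@H]1[C@@H](CC[C@@H]3C)C1(C)C | intermediate
38 | C9' 2-methylallyl compound, C9' as in the target | CC(=C)C[C@H]1c2c(OCc5ccccc5)cc(OCc5ccccc5)cc2O[C@]23CC[C@@]1(C)[C@H]2[C@H]1[C@@H](CC[C@@H]3C)C1(C)C | intermediate
39 | C9' isobutyl bisphenol | CC(C)C[C@H]1c2c(O)cc(O)cc2O[C@]23CC[C@@]1(C)[C@H]2[C@H]1[C@@H](CC[C@@H]3C)C1(C)C | intermediate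
40 | bis(dimethyliminium) dichloride of the target dialdehyde | CC(C)C[C@H]1c2c(O)c(C=[N+](C)C)c(O)c(C=[N+](C)C)c2O[C@]23CC[C@@]1(C)[C@H]2[C@H]1[C@@H](CC[C@@H]3C)C1(C)C.[Cl-].[Cl-] | intermediate
41 | CNP0189833.2 | CC(C)C[C@H]1c2c(O)c(C=O)c(O)c(C=O)c2O[C@]23CC[C@@]1(C)[C@H]2[C@H]1[C@@H](CC[C@@H]3C)C1(C)C | target

**Step count and risks**

Total step count: 28. Longest linear sequence: 26 (steps 1–21 and 24–28); the aryl branch (steps 22–23) joins at step 24.

Steps most likely to fail:

1. Step 17. The carbene may be consumed by dimerisation or by C–H insertion (into the C10 methyl group or the allylic C5–H) before it reaches the hindered alkene through a seven-membered closure. Fallback, setting out from 21 and returning at 24: the acid is coupled with N,O-dimethylhydroxylamine (EDC, i-Pr2NEt) to the Weinreb amide F1. Vinylmagnesium bromide gives the vinyl ketone F2. Ring-closing metathesis with the second-generation Grubbs catalyst, with loss of 2-methylpropene, closes the cycloheptenone F3. Sulfur-ylide cyclopropanation with diphenylsulfonium isopropylide then adds the CMe2 unit across C6=C7 from the face syn to H5 to give 24.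

2. Step 26. The allylsilane may attack the benzylic cation on the wrong face, because the seven-membered ring can twist either toward C5 or toward the C2–C3 bridge; this would give the C9' epimer. Fallback, setting out from 36 and returning at 39: the order of bond formation at C9' is reversed. Isobutyllithium with CeCl3 adds to the ketone to give the tertiary benzylic alcohol F7. Ionic hydrogenation (Et3SiH, CF3CO2H, CH2Cl2, −40 °C) then delivers hydride instead of carbon to the face that the cation exposes, giving the isobutyl bis(benzyl ether) F8 with the opposite sense at C9'. Hydrogenolysis as in step 27 gives 39.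

3. Step 24. The ortho-fluoroaryllithium may lose LiF to an aryne before it adds to the hindered lactone, or the lithium alkoxide may be too poor a nucleophile for the SNAr closure. Fallback, setting out from 27 and returning at 36: the primary alcohol of the diol is oxidised with TEMPO and PhI(OAc)2 in CH2Cl2 to the hydroxy aldehyde F4, which reacts with 34 (2.2 equiv) at −78 °C to give the benzylic carbinol F5. Dess–Martin oxidation gives the hydroxy ketone F6, and KHMDS in THF/DMF at 60 °C effects the SNAr closure to 36.

**Further compounds**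

F1 | step 17 | Weinreb amide of acid 21 | CON(C)C(=O)C[C@H](C)[C@@]1(O[Si](CC)(CC)CC)CC[C@](C)(COCc2ccccc2)[C@H]1C=C(C)C
F2 | step 17 | vinyl ketone (C8 ketone, C7 vinyl) | C=CC(=O)C[C@H](C)[C@@]1(O[Si](CC)(CC)CC)CC[C@](C)(COCc2ccccc2)[C@H]1C=C(C)C
F3 | step 17 | cis-fused cycloheptenone (C6=C7, C8 ketone) | O=C1C[C@H](C)[C@@]2(O[Si](CC)(CC)CC)CC[C@](C)(COCc3ccccc3)[C@H]2C=C1
F4 | step 24 | tricyclic hydroxy aldehyde (C1 α-OH, C4 α-CHO) | C1C[C@H](C)[C@@]2(O)CC[C@](C)(C=O)[C@H]2[C@H]4[C@@H]1C4(C)C
F5 | step 24 | benzylic carbinol from F4 and 34 (C9' epimers) | C1C[C@H](C)[C@@]2(O)CC[C@](C)(C(O)c3c(F)cc(OCc5ccccc5)cc3OCc3ccccc3)[C@H]2[C@H]4[C@@H]1C4(C)C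
F6 | step 24 | hydroxy aryl ketone (protonated form of 35) | C1C[C@H](C)[C@@]2(O)CC[C@](C)(C(=O)c3c(F)cc(OCc5ccccc5)cc3OCc3ccccc3)[C@H]2[C@H]4[C@@H]1C4(C)C
F7 | step 26 | C9' tertiary benzylic alcohol bearing isobutyl (C9' epimers) | CC(C)CC1(O)c2c(OCc5ccccc5)cc(OCc5ccccc5)cc2O[C@]23CC[C@@]1(C)[C@H]2[C@H]1[C@@H](CC[C@@H]3C)C1(C)C
F8 | step 26 | C9' isobutyl bis(benzyl ether) | CC(C)C[C@H]1c2c(OCc5ccccc5)cc(OCc5ccccc5)cc2O[C@]23CC[C@@]1(C)[C@H]2[C@H]1[C@@H](CC[C@@H]3C)C1(C)C
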